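**Retrosynthetic overview** (target numbering: O1, C2 heptyl, C3, C4 ketone, C4a, C5, C6 decyl, O7, C8 lactone C=O, C8a)
- Ring A (the dihydropyranone) is closed last: the C8a–O1 enol ether comes from acid cyclodehydration of a δ-hydroxy, enolised 2,4-dioxo lactone.
- Key C–C disconnection: C4–C4a, ketone carbon to the β-carbon of an unsaturated δ-lactone. Forward, a masked acyl anion (2-lithio-1,3-dithiane) adds 1,4 to the lactone and the enolate is hydroxylated at C8a in the same flask.
- The acyl anion is made in that flask from a 2-silyl-1,3-dithiane and (S)-1,2-epoxynonane by Brook anion relay, which sets C2 and silylates its oxygen.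
- Ring B (the δ-lactone) is made first from (S)-1,2-epoxydodecane and ethyl propiolate (sets C6), then cis-semihydrogenation and lactonisation.
- Ring order: B, then A.

Assumption: (S)-1,2-epoxydodecane and (S)-1,2-epoxynonane are bought as single enantiomers (catalogue items; each is otherwise one hydrolytic kinetic resolution away from the cheap racemate).

**Step 1**
Reactants: 1 (S)-2-decyloxirane [(S)-1,2-epoxydodecane]; 2 ethyl propiolate
Product: 3 ethyl (5S)-5-hydroxypentadec-2-ynoate
Conditions: 2, n-BuLi, THF, −78 °C; BF3·OEt2; then 1, −78 °C, 2 h; aq NH4Cl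
Reagents that add atoms: none
Why: Yamaguchi–Hirao alkynylation: the lithium acetylide/BF3 pair opens the terminal epoxide by SN2 at its CH2 carbon, so the C–O stereocentre of 1 is carried over untouched as C5 (S).

**Step 2**
Reactants: 3 ethyl (5S)-5-hydroxypentadec-2-ynoate
Product: 5 (6S)-6-decyl-5,6-dihydro-2H-pyran-2-one, via Z-hydroxy enoate 4 (not isolated)
Conditions: H2 (1 atm), Pd/CaCO3 poisoned with Pb(OAc)2 (Lindlar catalyst), quinoline, toluene, rt; filter; TsOH·H2O (5 mol %), 60 °C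
Reagents that add atoms: none
Why: Lindlar cis-semihydrogenation gives the Z-enoate, whose δ-hydroxyl then lactonises by acid-catalysed transesterification; the stereocentre is not involved.

**Step 3**
Reactants: 6 tert-butyl(1,3-dithian-2-yl)dimethylsilane [2-TBS-1,3-dithiane]; 7 (S)-2-heptyloxirane [(S)-1,2-epoxynonane]; 5 (6S)-6-decyl-5,6-dihydro-2H-pyran-2-one
Product: 11 (3R,4S,6S)-6-decyl-3-hydroxy-4-{2-[(2S)-2-(tert-butyldimethylsilyloxy)nonyl]-1,3-dithian-2-yl}oxan-2-one, via lithium alkoxide 8 (not isolated), via dithianyllithium 9 (not isolated), via lithium enolate 10 (not isolated)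
Conditions: 6, t-BuLi, Et2O, −78 → −45 °C; 7, −78 → −25 °C; HMPA, THF, −78 → −40 °C; 5, THF, −78 °C; (1S)-(+)-(10-camphorsulfonyl)oxaziridine, −78 → −40 °C; aq NH4Cl
Reagents that add atoms: (1S)-(+)-(10-camphorsulfonyl)oxaziridine, CC1(C)[C@@H]2CC[C@]13CS(=O)(=O)N4O[C@@]34C2
Why: Proposed new method: a one-flask merger of three known events, the closest known reactions being Smith-type dithiane linchpin couplings and tandem conjugate addition–enolate oxidation: (i) Corey–Seebach dithiane umpolung with HMPA-triggered 1,4-Brook anion relay, in which lithiated 6 opens 7 at its CH2 carbon (C–O stereocentre untouched) and the silyl group then moves from carbon to oxygen, regenerating an acyl-anion equivalent at the same carbon; (ii) HMPA-promoted Michael (Stetter-type) addition of this soft anion to C4 of 5, anti to the C6 decyl group, which joins the future ketone carbon to the β-carbon of the enoate; (iii) Davis hydroxylation of the resulting lithium enolate anti to the new C4 substituent, the two new ring stereocentres (3R,4S) being erased later.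

**Step 4**
Reactants: 11 (3R,4S,6S)-6-decyl-3-hydroxy-4-{2-[(2S)-2-(tert-butyldimethylsilyloxy)nonyl]-1,3-dithian-2-yl}oxan-2-one
Product: 12 (6S)-6-decyl-3-hydroxy-4-{2-[(2S)-2-(tert-butyldimethylsilyloxy)nonyl]-1,3-dithian-2-yl}-5,6-dihydro-2H-pyran-2-one (enol tautomer of the 2,3-dione)
Conditions: Dess–Martin periodinane (1.5 equiv), pyridine, dry CH2Cl2, 0 °C → rt
Reagents that add atoms: none
Why: Dess–Martin oxidation of the secondary α-hydroxy lactone gives the α-keto lactone, which enolises into conjugation; short, buffered, anhydrous conditions leave the dithiane and silyl ether alone, and C3 and C4 become sp2.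

**Step 5**
Reactants: 12 (6S)-6-decyl-3-hydroxy-4-{2-[(2S)-2-(tert-butyldimethylsilyloxy)nonyl]-1,3-dithian-2-yl}-5,6-dihydro-2H-pyran-2-one
Product: 15 (2S,6S)-6-decyl-2-heptyl-2,3,5,6-tetrahydropyrano[3,4-b]pyran-4,8-dione (CNP0087259.2), via silyloxy diketone 13 (not isolated), via hydroxy diketone 14 (not isolated)
Conditions: Hg(ClO4)2·3H2O, MeCN/H2O 4:1, 0 °C, 30 min; then 48% aq HF, rt (same flask); NaHCO3 work-up
Reagents that add atoms: water, O
Why: Thiophilic Hg-assisted dithiane hydrolysis (Corey–Seebach unmasking) reveals the acyl ketone and HF cleaves the silyl ether; the freed δ-hydroxyl then adds to the electrophilic C3 carbonyl of the enolised 2,4-dioxo system and loses water under the acid present (the classical δ-hydroxy-β-diketone to 2,3-dihydro-4H-pyran-4-one cyclodehydration), with neither C–O stereocentre touched.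

**Compound list**
1 | (S)-2-decyloxirane [(S)-1,2-epoxydodecane] | CCCCCCCCCC[C@H]1CO1 | starting material
2 | ethyl propiolate | C#CC(=O)OCC | starting material
3 | ethyl (5S)-5-hydroxypentadec-2-ynoate | CCCCCCCCCC[C@H](O)CC#CC(=O)OCC | intermediate
4 | ethyl (2Z,5S)-5-hydroxypentadec-2-enoate | CCCCCCCCCC[C@H](O)C/C=C\C(=O)OCC | intermediate (not isolated)
5 | (6S)-6-decyl-5,6-dihydro-2H-pyran-2-one | CCCCCCCCCC[C@H]1CC=CC(=O)O1 | intermediate
6 | tert-butyl(1,3-dithian-2-yl)dimethylsilane | CC(C)(C)[Si](C)(C)C1SCCCS1 | starting material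
7 | (S)-2-heptyloxirane [(S)-1,2-epoxynonane] | CCCCCCC[C@H]1CO1 | starting material
8 | lithium (2S)-1-[2-(tert-butyldimethylsilyl)-1,3-dithian-2-yl]nonan-2-olate | CCCCCCC[C@H](O[Li])CC1([Si](C)(C)C(C)(C)C)SCCCS1 | intermediate (not isolated)
9 | {2-[(2S)-2-(tert-butyldimethylsilyloxy)nonyl]-1,3-dithian-2-yl}lithium | CCCCCCC[C@H](O[Si](C)(C)C(C)(C)C)CC1([Li])SCCCS1 | intermediate (not isolated)
10 | lithium (4S,6S)-6-decyl-4-{2-[(2S)-2-(tert-butyldimethylsilyloxy)nonyl]-1,3-dithian-2-yl}-5,6-dihydro-4H-pyran-2-olate | CCCCCCCCCC[C@H]1C[C@H](C2(C[C@H](CCCCCCC)O[Si](C)(C)C(C)(C)C)SCCCS2)C=C(O[Li])O1 | intermediate (not isolated)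
11 | (3R,4S,6S)-6-decyl-3-hydroxy-4-{2-[(2S)-2-(tert-butyldimethylsilyloxy)nonyl]-1,3-dithian-2-yl}oxan-2-one | CCCCCCCCCC[C@H]1C[C@H](C2(C[C@H](CCCCCCC)O[Si](C)(C)C(C)(C)C)SCCCS2)[C@@H](O)C(=O)O1 | intermediate
12 | (6S)-6-decyl-3-hydroxy-4-{2-[(2S)-2-(tert-butyldimethylsilyloxy)nonyl]-1,3-dithian-2-yl}-5,6-dihydro-2H-pyran-2-one | CCCCCCCCCC[C@H]1CC(C2(C[C@H](CCCCCCC)O[Si](C)(C)C(C)(C)C)SCCCS2)=C(O)C(=O)O1 | intermediate
13 | (6S)-4-[(3S)-3-(tert-butyldimethylsilyloxy)decanoyl]-6-decyl-3-hydroxy-5,6-dihydro-2H-pyran-2-one | CCCCCCCCCC[C@H]1CC(C(=O)C[C@H](CCCCCCC)O[Si](C)(C)C(C)(C)C)=C(O)C(=O)O1 | intermediate (not isolated)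
14 | (6S)-6-decyl-3-hydroxy-4-[(3S)-3-hydroxydecanoyl]-5,6-dihydro-2H-pyran-2-one | CCCCCCCCCC[C@H]1CC(C(=O)C[C@H](CCCCCCC)O)=C(O)C(=O)O1 | intermediate (not isolated)
15 | (2S,6S)-6-decyl-2-heptyl-2,3,5,6-tetrahydropyrano[3,4-b]pyran-4,8-dione | CCCCCCCCCC[C@H]1CC2=C(O[C@@H](CCCCCCC)CC2=O)C(=O)O1 | target

**Totals**
Total step count: 5.
Longest linear sequence: 5 steps (1 → 3 → 5 → 11 → 12 → 15); 6 and 7 enter in step 3.

**Steps most likely to fail, with fallbacks**

Step 3. The strongly basic lithium dithiane may attack the lactone carbonyl or deprotonate C5 of 5 instead of adding 1,4. The fallback sets out from 5 (with 6 and 7) and returns at 11. The relay is run only as far as anion 9, which is quenched with CO2 to give 2-[(2S)-2-(tert-butyldimethylsilyloxy)nonyl]-1,3-dithiane-2-carboxylic acid F1. Decarboxylative photoredox Giese addition of F1 to 5 (4CzIPN, K2HPO4, DMSO, blue LEDs, rt) then delivers the same dithianyl unit as a nucleophilic radical under base-free conditions, giving (4S,6S)-6-decyl-4-{2-[(2S)-2-(tert-butyldimethylsilyloxy)nonyl]-1,3-dithian-2-yl}oxan-2-one F2. Enolisation of F2 with LiN(SiMe3)2 in THF at −78 °C and hydroxylation with the same oxaziridine gives 11.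

Step 5. Dithiane hydrolysis next to the enolised keto lactone may be sluggish or messy, or the cyclodehydration may stall. The fallback sets out from 12 and returns at 15, closing ring A before unmasking the ketone. HF·pyridine in THF at 0 °C removes the silyl group to give (6S)-6-decyl-3-hydroxy-4-{2-[(2S)-2-hydroxynonyl]-1,3-dithian-2-yl}-5,6-dihydro-2H-pyran-2-one F4. TsOH (cat.) in toluene with 4 Å sieves at 50 °C forms the cyclic hemiketal at C3 and dehydrates it to the spiro-dithiane enol ether (2S,6S)-6-decyl-2-heptyl-2,3,5,6-tetrahydro-8H-spiro[pyrano[3,4-b]pyran-4,2'-[1,3]dithian]-8-one F5. Its dithiane, now activated by the ring oxygen, is hydrolysed without metal or oxidant (MeI, CaCO3, MeCN/H2O 9:1, 45 °C) to 15.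

Step 4. The hindered 3-hydroxyl may oxidise slowly, and the sulfur or the enol product may be attacked by the periodinane. The fallback sets out from enolate 10 (in the step 3 flask) and returns at 12, so that the alcohol is never made. Dry O2 is passed through the −78 °C solution of 10 in place of the oxaziridine, and AcOH quench gives (3R,4S,6S)-6-decyl-3-hydroperoxy-4-{2-[(2S)-2-(tert-butyldimethylsilyloxy)nonyl]-1,3-dithian-2-yl}oxan-2-one F3. Kornblum–DeLaMare-type dehydration of F3 through its peracetate (Ac2O, Et3N, cat. DMAP, CH2Cl2, 0 °C) gives 12 directly.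

**Further compounds**
F1 | step 3 | 2-[(2S)-2-(tert-butyldimethylsilyloxy)nonyl]-1,3-dithiane-2-carboxylic acid | CCCCCCC[C@H](O[Si](C)(C)C(C)(C)C)CC1(C(=O)O)SCCCS1
F2 | step 3 | (4S,6S)-6-decyl-4-{2-[(2S)-2-(tert-butyldimethylsilyloxy)nonyl]-1,3-dithian-2-yl}oxan-2-one | CCCCCCCCCC[C@H]1C[C@H](C2(C[C@H](CCCCCCC)O[Si](C)(C)C(C)(C)C)SCCCS2)CC(=O)O1
F3 | step 4 | (3R,4S,6S)-6-decyl-3-hydroperoxy-4-{2-[(2S)-2-(tert-butyldimethylsilyloxy)nonyl]-1,3-dithian-2-yl}oxan-2-one | CCCCCCCCCC[C@H]1C[C@H](C2(C[C@H](CCCCCCC)O[Si](C)(C)C(C)(C)C)SCCCS2)[C@@H](OO)C(=O)O1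
F4 | step 5 | (6S)-6-decyl-3-hydroxy-4-{2-[(2S)-2-hydroxynonyl]-1,3-dithian-2-yl}-5,6-dihydro-2H-pyran-2-one | CCCCCCCCCC[C@H]1CC(C2(C[C@H](CCCCCCC)O)SCCCS2)=C(O)C(=O)O1
F5 | step 5 | (2S,6S)-6-decyl-2-heptyl-2,3,5,6-tetrahydro-8H-spiro[pyrano[3,4-b]pyran-4,2'-[1,3]dithian]-8-one | CCCCCCCCCC[C@H]1CC2=C(O[C@@H](CCCCCCC)CC23SCCCS3)C(=O)O1
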